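**Plan**

- Retrosynthetic cuts, in order: N–C1 of the azonine (ring C); C4–C5 of the cyclopentanone (ring B), traced back to a C5 aldehyde and a C4≡C3 alkyne grown from an ester on C12; then C12–C7 and C14=C15 of ring A.
- Enabling feature: ring A (C7, C8, C15, C14, C13, C12) is a masked 3-methylcyclohexenone (C13 carbonyl, C14=C15 carrying C16). Its contiguous centres C12 (quaternary) and C7 lie on the bond between the α-carbon of a β-keto ester and the β-carbon of an enone.
- Forward order: ring A by amine-catalysed Michael addition and ring closure at C14=C15; ring B by nickel-catalysed reductive ynal cyclisation; ring C by intramolecular N-alkylation.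
- C14 carries a phosphonate so that ring A can only close by olefination of C15. The bare 1,5-diketone would be expected to close in the opposite, Robinson sense (C16 onto C13).
- Stereochemistry: C7 and C12 from the cinchona-derived amine; C13 from a Luche reduction anti to the ester; C15 from hydroxyl-directed epoxidation and hydride opening; the C4=C3 geometry from syn addition across the alkyne.

Key step: step 6

Remark: atoms are numbered N–C1–C2–C3=C4–C5(=O)–C6–C7–C8–C15(C16)–C14–C13–C12, with C12 also bonded to C4, C7 and C11, and C11–C10–C9–N; the C5 carbinol centre of 27–31 and the acetal carbon of 17 carry no descriptor because both are removed later.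

**Route**

Step 1
Reactants: 1 3-(methylamino)propan-1-ol
Product: 2 tert-butyl (3-hydroxypropyl)(methyl)carbamate
Conditions: Boc2O, CH2Cl2, 0 °C → rt
Reagents that add atoms: di-tert-butyl dicarbonate, CC(C)(C)OC(=O)OC(=O)OC(C)(C)C
Why: Carbamate formation at the more nucleophilic secondary amine should leave the primary alcohol free.

Step 2
Reactants: 2 tert-butyl (3-hydroxypropyl)(methyl)carbamate
Product: 3 tert-butyl (3-iodopropyl)(methyl)carbamate
Conditions: I2, PPh3, imidazole, CH2Cl2, 0 °C → rt
Reagents that add atoms: iodine, II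
Why: Appel-type iodination replaces the primary hydroxyl by SN2 displacement of the alkoxyphosphonium ion.

Step 3
Reactants: 4 (diethoxyphosphoryl)acetic acid; 5 potassium methyl malonate
Product: 7 methyl 4-(diethoxyphosphoryl)-3-oxobutanoate, via acyl imidazole 6 (not isolated)
Conditions: 1,1'-carbonyldiimidazole, THF, rt; then 5, MgCl2, Et3N, MeCN, rt → 45 °C; aqueous HCl work-up
Reagents that add atoms: none
Why: Masamune–Brooks decarboxylative Claisen condensation, in which the acyl imidazole acylates the magnesium enolate of the malonate half-ester and loss of CO2 leaves the β-keto ester.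

Step 4
Reactants: 7 methyl 4-(diethoxyphosphoryl)-3-oxobutanoate; 3 tert-butyl (3-iodopropyl)(methyl)carbamate
Product: 8 fragment 1, methyl 2-[3-[Boc(methyl)amino]propyl]-4-(diethoxyphosphoryl)-3-oxobutanoate (racemic)
Conditions: NaH (1 equiv), THF/DMF, 0 → 45 °C
Reagents that add atoms: none
Why: Acetoacetic ester alkylation, the monoanion forming at the most acidic position between ketone and ester (future C12) and reacting there with the primary iodide; C12 is formed racemic and stays enolisable.

Step 5
Reactants: 9 3-[(tert-butyldimethylsilyl)oxy]propanal; 10 1-(triphenylphosphoranylidene)propan-2-one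
Product: 11 fragment 2, (E)-6-[(tert-butyldimethylsilyl)oxy]hex-3-en-2-one
Conditions: CH2Cl2, rt
Reagents that add atoms: none
Why: Wittig olefination with the stabilised acyl ylide should give the (E)-enone.

Step 6
Reactants: 8 fragment 1; 11 fragment 2
Product: 13 ring A enone methyl (1R,6S)-1-[3-[Boc(methyl)amino]propyl]-6-[2-(TBSO)ethyl]-4-methyl-2-oxocyclohex-3-ene-1-carboxylate, via Michael adduct 12 (not isolated)
Conditions: 9-amino(9-deoxy)-epi-quinine (20 mol %), CF3CO2H (40 mol %), toluene, 30 °C; then Cs2CO3, MeCN, rt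
Reagents that add atoms: none
Why: Proposed new method: the primary amine condenses with enone 11 to an iminium ion shielded on one face by the quinoline, the protonated quinuclidine hydrogen-bonds the enol of keto ester 8, and C12 adds to C7 within this assembly (Michael addition); Cs2CO3 then deprotonates C14 between ketone and phosphonate, and intramolecular Horner–Wadsworth–Emmons olefination of the C15 ketone closes ring A in a 6-(enolendo)-exo-trig mode with loss of diethyl phosphate. The closest known reactions are the iminium-catalysed Michael addition of α-unsubstituted β-keto esters to enones with cinchona-derived primary amines and the intramolecular HWE cyclisation of keto phosphonates to cyclohexenones; an acyclic α-alkyl donor building a quaternary centre next to a β-substituted enone carbon has not been shown. C7 is set by the catalyst through the enone face, and C12 by the face of the hydrogen-bonded enol that meets it, which should place the ester cis and the aminopropyl arm trans to the C7 side chain. The step needs reaction at C12 and not at C14, which the higher acidity and enol content of the 1,3-dicarbonyl CH should secure, and it needs closure of C14 onto C15 and not of C16 onto C13, which the phosphonate secures because only C14 can olefinate.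

Step 7
Reactants: 13 ring A enone
Product: 14 allylic alcohol methyl (1R,2S,6S)-1-[3-[Boc(methyl)amino]propyl]-6-[2-(TBSO)ethyl]-2-hydroxy-4-methylcyclohex-3-ene-1-carboxylate
Conditions: NaBH4, CeCl3·7H2O, MeOH, −78 → −20 °C
Reagents that add atoms: none
Why: Luche 1,2-reduction, in which hydride should attack C13 axially on the half-chair with the C7 side chain equatorial, anti to the pseudoaxial ester on C12, so that the C13 hydroxyl ends cis to the ester.

Step 8
Reactants: 14 allylic alcohol
Product: 15 cis-epoxy alcohol (7R,12R,13R,14R,15S), the 14,15-epoxide of 14 on the face of the C13 hydroxyl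
Conditions: VO(acac)2 (5 mol %), t-BuOOH, CH2Cl2, 0 °C → rt
Reagents that add atoms: tert-butyl hydroperoxide, CC(C)(C)OO
Why: Hydroxyl-directed epoxidation, the vanadium alkylperoxide bound to the C13 alkoxide delivering oxygen to the C14=C15 face syn to the hydroxyl.

Step 9
Reactants: 15 cis-epoxy alcohol
Product: 16 triol (7R,12S,13S,15S) with C13–OH, tertiary C15–OH cis to it and C4H2OH on C12
Conditions: LiEt3BH (5 equiv), THF, 0 °C → rt
Reagents that add atoms: none
Why: Hydride reduction of the ester to C4H2OH and SN2 opening of the trisubstituted epoxide at the less substituted C14 (trans-diaxial, Fürst–Plattner), which leaves the oxygen on C15 as a tertiary alcohol cis to the C13 hydroxyl.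

Step 10
Reactants: 16 triol
Product: 17 p-methoxybenzylidene acetal bridging the C4 and C13 oxygens, C15–OH free
Conditions: 4-MeOC6H4CH(OMe)2, pyridinium p-toluenesulfonate, CH2Cl2, rt
Reagents that add atoms: 4-methoxybenzaldehyde dimethyl acetal, COc1ccc(C(OC)OC)cc1
Why: Acid-catalysed transacetalisation engages the C4/C13 1,3-diol in a six-membered acetal, while the tertiary C15 hydroxyl cannot take part.

Step 11
Reactants: 17 p-methoxybenzylidene acetal
Product: 18 C13 PMB ether with free C4H2OH and free C15–OH
Conditions: i-Bu2AlH, CH2Cl2, −78 → 0 °C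
Reagents that add atoms: none
Why: Regioselective reductive acetal opening, aluminium coordinating the less hindered primary oxygen so that the PMB group stays on the secondary C13 oxygen.

Step 12
Reactants: 18 C13 PMB ether diol
Product: 19 C4 aldehyde (7R,12R,13S,15S)
Conditions: Dess–Martin periodinane, CH2Cl2, 0 °C → rt
Reagents that add atoms: none
Why: Dess–Martin oxidation of the neopentyl primary alcohol, the tertiary alcohol being inert and the fully substituted C12 unable to epimerise.

Step 13
Reactants: 19 C4 aldehyde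
Product: 20 terminal alkyne C4≡C3–H on C12
Conditions: dimethyl (1-diazo-2-oxopropyl)phosphonate, K2CO3, MeOH, 0 °C → rt
Reagents that add atoms: dimethyl (1-diazo-2-oxopropyl)phosphonate, CC(=O)C(=[N+]=[N-])P(=O)(OC)OC
Why: Seyferth–Gilbert homologation in the Ohira–Bestmann variant, the alkylidene carbene rearranging by 1,2-hydride shift to the alkyne; the aldehyde has no α-hydrogen and C13 is protected against retro-aldol cleavage.

Step 14
Reactants: 20 terminal alkyne
Product: 21 homopropargylic alcohol C4≡C3–C2H2–C1H2OH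
Conditions: n-BuLi (2.1 equiv), THF, −78 °C; BF3·OEt2; ethylene oxide, −78 °C
Reagents that add atoms: ethylene oxide, C1CO1
Why: Opening of BF3-activated ethylene oxide by the lithium acetylide (Yamaguchi alkynylation) adds C2 and C1, the tertiary lithium alkoxide being a bystander.

Step 15
Reactants: 21 homopropargylic alcohol
Product: 22 C1 chloride
Conditions: PPh3, N-chlorosuccinimide, THF, 0 °C → rt
Reagents that add atoms: N-chlorosuccinimide, O=C1CCC(=O)N1Cl
Why: Appel chlorination by SN2 displacement at the primary carbinol, which the hindered tertiary C15 alcohol cannot undergo.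

Step 16
Reactants: 22 C1 chloride
Product: 23 C13,C15-diol
Conditions: 2,3-dichloro-5,6-dicyano-1,4-benzoquinone, CH2Cl2/pH 7 buffer, 0 °C
Reagents that add atoms: none
Why: Oxidative PMB ether cleavage (benzylic hydride abstraction, then hydrolysis of the oxocarbenium ion) frees the C13 alcohol.

Step 17
Reactants: 23 C13,C15-diol
Product: 24 C13,C15-diacetate
Conditions: Ac2O, 4-(dimethylamino)pyridine, Et3N, CH2Cl2, rt → 40 °C
Reagents that add atoms: acetic anhydride, CC(=O)OC(C)=O
Why: Nucleophile-catalysed acylation through the N-acetylpyridinium ion esterifies the secondary and, on warming, the tertiary alcohol.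

Step 18
Reactants: 24 diacetate
Product: 25 C5 primary alcohol
Conditions: HF·pyridine, pyridine, THF, 0 °C → rt
Reagents that add atoms: none
Why: Fluoride-mediated desilylation of the primary TBS ether under buffered conditions that acetates, carbamate and chloride tolerate.

Step 19
Reactants: 25 C5 primary alcohol
Product: 26 ynal (C5 aldehyde, 7S,12S,13S,15S)
Conditions: Dess–Martin periodinane, CH2Cl2, 0 °C → rt
Reagents that add atoms: none
Why: Dess–Martin oxidation of the primary alcohol to the aldehyde.

Step 20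
Reactants: 26 ynal
Product: 27 A/B bicycle (cis-hydrindane) with C5 triethylsilyl ether and exocyclic (E)-C4=C3 bearing the chloroethyl arm
Conditions: Ni(cod)2 (20 mol %), PBu3 (40 mol %), Et3SiH, THF, rt
Reagents that add atoms: triethylsilane, CC[SiH](CC)CC
Why: Nickel-catalysed reductive ynal cyclisation (Montgomery type), in which oxidative cyclisation of zerovalent nickel with aldehyde and alkyne forms C4–C5 in a five-membered oxanickelacycle and Si–H σ-bond metathesis followed by C–H reductive elimination places hydrogen on C3 syn to C5, fixing C2 cis to C12; the ring fusion is cis because C4 and C6 sit on the same face, and the C5 carbinol configuration is immaterial.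

Step 21
Reactants: 27 A/B bicycle
Product: 29 amino alcohol of the A/B bicycle having free NHMe plus free C5–OH plus C1 chloride, via silyl carbamate 28 (not isolated)
Conditions: t-BuMe2SiOTf, 2,6-lutidine, CH2Cl2, 0 °C → rt; then HF·pyridine, THF, 0 °C → rt
Reagents that add atoms: none
Why: Silyl triflate-mediated Boc cleavage (Ohfune conditions) gives the silyl carbamate, which HF·pyridine cleaves with loss of CO2 while also removing the triethylsilyl group, and the tertiary acetate, which strong protic acid could ionise, is spared.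

Step 22
Reactants: 29 amino alcohol
Product: 31 azonine allylic alcohol (rings A, B and C closed; C5–OH), via iodide 30 (not isolated)
Conditions: K2CO3, NaI (cat.), MeCN (2 mM), 70 °C
Reagents that add atoms: none
Why: Intramolecular SN2 N-alkylation after Finkelstein exchange closes the nine-membered ring at high dilution, helped by the cis relation of C2 and C12 on the C4=C3 bond, which holds the two chain ends close.

Step 23
Reactants: 31 azonine allylic alcohol
Product: 32 target (7S,12S,13S,15S)
Conditions: Dess–Martin periodinane, CH2Cl2, 0 °C → rt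
Reagents that add atoms: none
Why: Dess–Martin oxidation of the allylic C5 alcohol to the enone, which removes the undefined carbinol centre and touches no other stereocentre.

**Compound list**

1 | 3-(methylamino)propan-1-ol | CNCCCO | starting material
2 | tert-butyl (3-hydroxypropyl)(methyl)carbamate | CN(CCCO)C(=O)OC(C)(C)C | intermediate
3 | tert-butyl (3-iodopropyl)(methyl)carbamate | CN(CCCI)C(=O)OC(C)(C)C | intermediate
4 | (diethoxyphosphoryl)acetic acid | CCOP(=O)(CC(=O)O)OCC | starting material
5 | potassium methyl malonate (potassium 3-methoxy-3-oxopropanoate) | COC(=O)CC(=O)[O-].[K+] | starting material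
6 | diethyl [2-(1H-imidazol-1-yl)-2-oxoethyl]phosphonate | CCOP(=O)(CC(=O)n1ccnc1)OCC | intermediate (not isolated)
7 | methyl 4-(diethoxyphosphoryl)-3-oxobutanoate | CCOP(=O)(OCC)CC(=O)CC(=O)OC | intermediate
8 | fragment 1: methyl 2-[3-[(tert-butoxycarbonyl)(methyl)amino]propyl]-4-(diethoxyphosphoryl)-3-oxobutanoate, racemic | CCOP(=O)(OCC)CC(=O)C(CCCN(C)C(=O)OC(C)(C)C)C(=O)OC | intermediate
9 | 3-[(tert-butyldimethylsilyl)oxy]propanal | O=CCCO[Si](C)(C)C(C)(C)C | starting material
10 | 1-(triphenylphosphoranylidene)propan-2-one | CC(=O)C=P(c1ccccc1)(c1ccccc1)c1ccccc1 | starting material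
11 | fragment 2: (E)-6-[(tert-butyldimethylsilyl)oxy]hex-3-en-2-one | CC(=O)/C=C/CCO[Si](C)(C)C(C)(C)C | intermediate
12 | methyl (2R,3R)-2-[3-[(tert-butoxycarbonyl)(methyl)amino]propyl]-2-[(diethoxyphosphoryl)acetyl]-3-[2-[(tert-butyldimethylsilyl)oxy]ethyl]-5-oxohexanoate | CCOP(=O)(OCC)CC(=O)[C@](CCCN(C)C(=O)OC(C)(C)C)(C(=O)OC)[C@H](CCO[Si](C)(C)C(C)(C)C)CC(C)=O | intermediate (not isolated)
13 | methyl (1R,6S)-1-[3-[(tert-butoxycarbonyl)(methyl)amino]propyl]-6-[2-[(tert-butyldimethylsilyl)oxy]ethyl]-4-methyl-2-oxocyclohex-3-ene-1-carboxylate | CC1=CC(=O)[C@](CCCN(C)C(=O)OC(C)(C)C)(C(=O)OC)[C@H](CCO[Si](C)(C)C(C)(C)C)C1 | intermediate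
14 | methyl (1R,2S,6S)-1-[3-[(tert-butoxycarbonyl)(methyl)amino]propyl]-6-[2-[(tert-butyldimethylsilyl)oxy]ethyl]-2-hydroxy-4-methylcyclohex-3-ene-1-carboxylate | CC1=C[C@H](O)[C@](CCCN(C)C(=O)OC(C)(C)C)(C(=O)OC)[C@H](CCO[Si](C)(C)C(C)(C)C)C1 | intermediate
15 | (7R,12R,13R,14R,15S)-epoxy alcohol: 14,15-epoxide of 14, oxygen cis to the C13 hydroxyl and to the ester | C[C@@]12O[C@@H]1[C@H](O)[C@](CCCN(C)C(=O)OC(C)(C)C)(C(=O)OC)[C@H](CCO[Si](C)(C)C(C)(C)C)C2 | intermediate
16 | (7R,12S,13S,15S)-triol: cyclohexane with C13–OH, C15(CH3)–OH cis to it, C12 bearing CH2OH (cis to both hydroxyls) and the Boc(methyl)aminopropyl arm, C7 bearing the silyloxyethyl arm cis to CH2OH | C[C@@]1(O)C[C@H](O)[C@](CCCN(C)C(=O)OC(C)(C)C)(CO)[C@H](CCO[Si](C)(C)C(C)(C)C)C1 | intermediate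
17 | 4-methoxybenzylidene acetal of the C4/C13 diol of 16 (acetal carbon unassigned) | C[C@@]1(O)C[C@@H]2OC(c3ccc(OC)cc3)OC[C@]2(CCCN(C)C(=O)OC(C)(C)C)[C@H](CCO[Si](C)(C)C(C)(C)C)C1 | intermediate
18 | (7R,12S,13S,15S)-C13 4-methoxybenzyl ether of 16 | C[C@@]1(O)C[C@H](OCc2ccc(OC)cc2)[C@](CCCN(C)C(=O)OC(C)(C)C)(CO)[C@H](CCO[Si](C)(C)C(C)(C)C)C1 | intermediate
19 | (7R,12R,13S,15S)-C4 aldehyde of 18 | C[C@@]1(O)C[C@H](OCc2ccc(OC)cc2)[C@](CCCN(C)C(=O)OC(C)(C)C)(C=O)[C@H](CCO[Si](C)(C)C(C)(C)C)C1 | intermediate
20 | (7R,12S,13S,15S)-C12 ethynyl compound | C[C@@]1(O)C[C@H](OCc2ccc(OC)cc2)[C@](CCCN(C)C(=O)OC(C)(C)C)(C#C)[C@H](CCO[Si](C)(C)C(C)(C)C)C1 | intermediate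
21 | (7R,12S,13S,15S)-C12 4-hydroxybut-1-ynyl compound | C[C@@]1(O)C[C@H](OCc2ccc(OC)cc2)[C@](CCCN(C)C(=O)OC(C)(C)C)(C#CCCO)[C@H](CCO[Si](C)(C)C(C)(C)C)C1 | intermediate
22 | (7R,12S,13S,15S)-C12 4-chlorobut-1-ynyl compound | C[C@@]1(O)C[C@H](OCc2ccc(OC)cc2)[C@](CCCN(C)C(=O)OC(C)(C)C)(C#CCCCl)[C@H](CCO[Si](C)(C)C(C)(C)C)C1 | intermediate
23 | (7R,12S,13S,15S)-C13,C15-diol | C[C@@]1(O)C[C@H](O)[C@](CCCN(C)C(=O)OC(C)(C)C)(C#CCCCl)[C@H](CCO[Si](C)(C)C(C)(C)C)C1 | intermediate
24 | (7R,12S,13S,15S)-C13,C15-diacetate | C[C@@]1(OC(C)=O)C[C@H](OC(C)=O)[C@](CCCN(C)C(=O)OC(C)(C)C)(C#CCCCl)[C@H](CCO[Si](C)(C)C(C)(C)C)C1 | intermediate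
25 | (7R,12S,13S,15S)-diacetate with free C5H2OH | C[C@@]1(OC(C)=O)C[C@H](OC(C)=O)[C@](CCCN(C)C(=O)OC(C)(C)C)(C#CCCCl)[C@H](CCO)C1 | intermediate
26 | (7S,12S,13S,15S)-ynal (C5 aldehyde) | C[C@@]1(OC(C)=O)C[C@H](OC(C)=O)[C@](CCCN(C)C(=O)OC(C)(C)C)(C#CCCCl)[C@H](CC=O)C1 | intermediate
27 | (7R,12S,13S,15S)-cis-hydrindane: ring B with C5–OSiEt3 and exocyclic (E)-C4=C3H–CH2CH2Cl (C2 cis to C12), C5 unassigned | C[C@@]1(OC(C)=O)C[C@H](OC(C)=O)[C@]2(CCCN(C)C(=O)OC(C)(C)C)/C(=C\CCCl)C(O[Si](CC)(CC)CC)C[C@@H]2C1 | intermediate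
28 | tert-butyldimethylsilyl carbamate of 27 (N–CO2SiMe2t-Bu in place of N–Boc) | C[C@@]1(OC(C)=O)C[C@H](OC(C)=O)[C@]2(CCCN(C)C(=O)O[Si](C)(C)C(C)(C)C)/C(=C\CCCl)C(O[Si](CC)(CC)CC)C[C@@H]2C1 | intermediate (not isolated)
29 | amino alcohol: 27 with free NHMe and free C5–OH | C[C@@]1(OC(C)=O)C[C@H](OC(C)=O)[C@]2(CCCNC)/C(=C\CCCl)C(O)C[C@@H]2C1 | intermediate
30 | C1 iodide corresponding to 29 | C[C@@]1(OC(C)=O)C[C@H](OC(C)=O)[C@]2(CCCNC)/C(=C\CCI)C(O)C[C@@H]2C1 | intermediate (not isolated)
31 | (7R,12S,13S,15S)-azonine allylic alcohol: target skeleton with C5–OH in place of the ketone, C5 unassigned | C[C@@]1(OC(C)=O)C[C@H](OC(C)=O)[C@]23CCCN(C)CC/C=C2/C(O)C[C@@H]3C1 | intermediate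
32 | CNP0386920.1, (7S,12S,13S,15S)-13,15-diacetoxy-N-methyl azonine-fused hydrindenone with (E)-C4=C3 | C[C@@]1(OC(C)=O)C[C@H](OC(C)=O)[C@]23CCCN(C)CC/C=C2/C(=O)C[C@@H]3C1 | target

**Count and risks**

Total steps: 23. Longest linear sequence: 21 steps (steps 1, 2, 4 and 6–23).

Steps most likely to fail:

1. Step 6. The Michael addition may proceed through C14 instead of C12, facial discrimination at the congested C12–C7 bond may be poor, or the adduct may revert by retro-Michael cleavage before olefination. Fallback, setting out from 7 and 11: the α-unsubstituted keto ester 7, a donor of the class for which this amine-salt catalysis is established, is added to 11 to give methyl (3R)-2-[(diethoxyphosphoryl)acetyl]-3-[2-[(tert-butyldimethylsilyl)oxy]ethyl]-5-oxohexanoate F1. Cs2CO3 closes it by the same intramolecular HWE reaction to methyl (6S)-6-[2-[(tert-butyldimethylsilyl)oxy]ethyl]-4-methyl-2-oxocyclohex-3-ene-1-carboxylate F2. Alkylation of the enolate of F2 with iodide 3 (K2CO3, DMF) should occur anti to the C7 side chain, so the quaternary centre is set by the substrate, and the route is rejoined at 13.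

2. Step 9. Trans-diaxial hydride delivery to C14 has to pass through the less favoured half-chair, with the C7 side chain and the C13 oxygen pseudoaxial, so the opening may be slow or may lose regioselectivity. Fallback, setting out from 15: Dess–Martin oxidation gives the (7R,12R,14S,15S)-α,β-epoxy ketone F3. SmI2 (THF/MeOH, −78 °C) cleaves the C14–O bond through the ketyl, independent of ring conformation, to the (7R,12R,15S)-β-hydroxy ketone F4. Chelation-controlled reduction (Et2BOMe, NaBH4, Narasaka–Prasad) should give the (7R,12R,13S,15S)-syn-diol ester F5. LiBH4 then reduces the ester, and the route is rejoined at 16.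

3. Step 22. Intermolecular N-alkylation (oligomerisation) may outrun the nine-membered ring closure. Fallback, setting out from 27: NaI in acetone gives the C1 iodide of 27 F6. AgBF4 in DMSO followed by Et3N (silver-assisted Kornblum oxidation) gives the C1 aldehyde F7. The silyl triflate/2,6-lutidine and HF·pyridine sequence of step 21 releases the amino aldehyde F8, which is not isolated. It is closed at high dilution by intramolecular reductive amination with NaBH(OAc)3, so the ring forms through a reversible iminium ion instead of an irreversible displacement, and the route is rejoined at 31.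

Further compounds
F1 | step 6 | methyl (3R)-2-[(diethoxyphosphoryl)acetyl]-3-[2-[(tert-butyldimethylsilyl)oxy]ethyl]-5-oxohexanoate (C2 epimers) | CCOP(=O)(OCC)CC(=O)C(C(=O)OC)[C@H](CCO[Si](C)(C)C(C)(C)C)CC(C)=O
F2 | step 6 | methyl (6S)-6-[2-[(tert-butyldimethylsilyl)oxy]ethyl]-4-methyl-2-oxocyclohex-3-ene-1-carboxylate (C1 epimerisable) | CC1=CC(=O)C(C(=O)OC)[C@H](CCO[Si](C)(C)C(C)(C)C)C1
F3 | step 9 | (7R,12R,14S,15S)-α,β-epoxy ketone, the C13 ketone of 15 | C[C@@]12O[C@@H]1C(=O)[C@](CCCN(C)C(=O)OC(C)(C)C)(C(=O)OC)[C@H](CCO[Si](C)(C)C(C)(C)C)C2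
F4 | step 9 | (7R,12R,15S)-β-hydroxy ketone with C15 tertiary alcohol, C13 ketone and methyl ester | C[C@@]1(O)CC(=O)[C@](CCCN(C)C(=O)OC(C)(C)C)(C(=O)OC)[C@H](CCO[Si](C)(C)C(C)(C)C)C1
F5 | step 9 | (7R,12R,13S,15S)-cis-C13,C15-diol methyl ester | C[C@@]1(O)C[C@H](O)[C@](CCCN(C)C(=O)OC(C)(C)C)(C(=O)OC)[C@H](CCO[Si](C)(C)C(C)(C)C)C1
F6 | step 22 | C1 iodide of 27 | C[C@@]1(OC(C)=O)C[C@H](OC(C)=O)[C@]2(CCCN(C)C(=O)OC(C)(C)C)/C(=C\CCI)C(O[Si](CC)(CC)CC)C[C@@H]2C1
F7 | step 22 | C1 aldehyde derived from 27 | C[C@@]1(OC(C)=O)C[C@H](OC(C)=O)[C@]2(CCCN(C)C(=O)OC(C)(C)C)/C(=C\CC=O)C(O[Si](CC)(CC)CC)C[C@@H]2C1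
F8 | step 22 | amino aldehyde with free NHMe, free C5–OH and C1 aldehyde | C[C@@]1(OC(C)=O)C[C@H](OC(C)=O)[C@]2(CCCNC)/C(=C\CC=O)C(O)C[C@@H]2C1
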